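All constants were chosen freely; the flask was simulated.

At early times the G in this flask is its seed, 2.50 mM against 0.050 M of E, and the step making G from E + G adds to that partner as E falls: an autocatalytic decay.

E 0.050 M; G 2.50 mM; time 5.0 d

    E + G → E.G (k1 = 0.15 M⁻¹ min⁻¹)
    E + G → 2 G (k2 = 5.9 M⁻¹ min⁻¹)
    E → G (k3 = 2.1 × 10⁻⁶ min⁻¹)

- why nothing more happens at 5.0 d, or that something still does (forward and back rates have come level / it is still moving / all of E has reacted)
- part of the E gone at 5.0 d
- the G standing at 5.0 d, as a percentage of the E charged
- the E.G standing at 5.0 d, as a percentage of the E charged
- amount of G if the flask were left three thousand times as long, in percent of the E charged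

- percent here means E units held: one E.G counts as two
- the reaction counts as stopped when no species that holds the E and the seed together changes by six tenths of a point or more over the second half of the time
- run time (flask): 5.0 d

1. I work with the fraction of E left, not with what is made. The two E + G steps together lower ln cE at the rate (k1 + k2)·cG, and the conversion of E into G adds to that.

2. In this flask cG stays at or above its charge, because the step making G, at 5.9 M⁻¹ min⁻¹, is faster than the step taking it, at 0.15 M⁻¹ min⁻¹.

3. So 109 is the decay number N of this flask: (k1 + k2) times the charged cG times the time, a floor under the natural logarithm of charged E over E left.

4. Now the question turned round. For "still moving", the E standing at half time must exceed the stopping margin, which is more than one part in 200. That needs N below 10.6. This flask stands at ten times that, so I say all of E has reacted, with 100% of E gone.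

5. The forecast says all of E has reacted, with conversion 100%, G 100%, E.G 4.96% and, left far longer, G 100%. Its ground is that “The autocatalytic step burns E within an hour or so at these concentrations”.

6. The simulation gives all of E has reacted, with conversion 100%, G 100%, E.G 4.96% and, left far longer, G 100%.

This flask has come to rest: E stands at 0% at 5.00 d, and the largest move over the second half is 0 percentage points. The conversion of E into G turned over 0%, and striking it out leaves G at 100%. With N at 109, the natural logarithm of the fraction of E left lies below −109, so ten times the time has at most that fraction to change. At 50.0 d N reads 1090, G stands at 100% and E.G at 4.96%. A neighbour flask, charged with 0.020 M of E, keeps N at 109, since cE does not enter it, and holds E at 0% at 5.00 d.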